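**The question.** The ash flask, with 33.0 mM of starting material in 200 mM of reagent, was what I had to foretell from the oak, elm and alder runs.

| flask | starting material | reagent | catalyst | time |
|---|---|---|---|---|
| oak | 100 mM | 100 mM | 8.00 mM |  |
| elm | 100 mM | 100 mM | 12.0 mM |  |
| alder | 100 mM | 150 mM | 8.00 mM |  |
| ash | 33.0 mM | 200 mM | 8.00 mM | 63 min |

- oak run (time / min: [target] / mM): 10: 13.0; 21: 24.9; 32: 32.7; 42: 37.1; 52: 41.0; 63: 43.1
- elm run (time / min: [target] / mM): 10: 19.3; 21: 34.2; 32: 42.6; 42: 47.1; 52: 50.0; 63: 50.6
- alder run (time / min: [target] / mM): 10: 14.0; 21: 25.4; 32: 34.1; 42: 39.4; 52: 42.3; 63: 44.7

(each reading ± 0.3 mM)

- Overall: starting material + reagent -> target, with catalyst as catalyst.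
- Constant volume, constant temperature.
- A reading of a species includes what of it is bound.
- "The second partner" is reagent.
- An order is taken over about fifteen percent of the charge, up and down.

- apparent order in [reagent] of the starting rate, round the charge of the oak run (the rate where two percent of its starting material have turned into target)
- apparent order in [catalyst] of the starting rate, round the charge of the oak run (the rate where two percent of its starting material have turned into target)
- target in the ash run at 63 min, as a share of the starting material charged

**The orders.** I read the catalyst order from the first readings of elm and oak as 0.975, and the reagent order from alder and oak as 0.183. That second figure rests on a gap of 1.00 mM against a scatter of 0.3 mM, so I summed the readings of each run instead and got an order n of 0.102, which I committed to, although it is a reading over the whole run and not of the start.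

**Clearing constant.** I treated the starting material as pseudo-first-order, with a clearing constant κ read from the first alder reading as 0.0151 min⁻¹. The objection could not be computed away, since oak, elm and alder share one charge of 100 mM of starting material, so first order was my assumption. Scaled by n to the reagent of ash, κ became 0.0155 min⁻¹, which promised 62.4% cleared by 63 min.

**Kept share.** But the same reckoning promised alder 61.4%, and alder showed 44.7%. So I defined ρ, the kept share, as the target found over the amount κ says was cleared, which for alder at 63 min is 0.729. Oak gave 0.738, but elm, which cleared faster, gave 0.683, so ρ was no constant across these runs. Since κ for ash stood at 0.0155 min⁻¹ beside 0.0151 min⁻¹ for alder, I kept the alder value and estimated 45.5%.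

**The forecast.** The forecast gave 0.15 and 1 for the orders and 60% for ash, within 45% to 82%, holding that “the stall probably comes from catalyst loss over time”.

**The result.** The flask gave orders of 0.094 in reagent and 1.0 in catalyst, and 45.4% for ash.

    catalyst + starting material + reagent → target + catalyst (252.6 L² mol⁻² min⁻¹)
    catalyst + reagent ⇌ idle catalyst-reagent complex, settled at all times (120.0 L mol⁻¹)
    target → decomposed product (0.009600 min⁻¹)

**What ρ measured.** The kept share stood below one through the turning of target into decomposed product. The proof is the ash flask run without that step, which reached 63.7% where the real flask reached 45.4%, a drop of 18 percentage points. Applied to that second flask, ρ of 0.729 turns its 63.7% into 46.4%, against the 45.4% of the ash flask.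

(The readings stem from a simulated flask for an exercise; noise was put on by code.)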